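**Plan**
- Retrosynthesis: the acid is closed back onto the C7 oxygen as a six-membered lactone, the C5 and C4' hydroxyls are masked as methyl and benzyl ethers, and ring C is cut at C3–C4 and O1–C2 into a salicylaldehyde lactone (ring A plus C4) and an aroyl sulfoxonium ylide (C3, C2, ring B).
- Enabling feature: the C8 side chain holds the C7 oxygen in the lactone and the C5 oxygen is an ether, so the only free hydroxyl on ring A is the future O1, lying between C8 and the formyl carbon (future C4). Ring C can therefore close only on the C8 side.
- Forward order: the lactone ring comes first (4-phenylcoumarin from cotoin, then conjugate reduction), then formylation at the future C4a, then ring C by annulation with the ylide, then ether cleavage, and last the opening of the lactone to the acid.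
- Stereochemistry: the single benzylic centre (R; aryl C8 > phenyl > CH2CO2H > H) is set by ligand-controlled CuH 1,4-reduction of the coumarin and is not touched afterwards.

Key step: step 5

Assumptions (remarks on the chemistry):
- Cotoin is taken as a purchasable natural benzophenone.
- The R antipode of DTBM-SEGPHOS is written for step 2 by analogy with simple 4-arylcoumarins; if the sense of induction proves opposite, the S ligand would be used.

**Route**

Step 1
Reactants: 1 cotoin (2,6-dihydroxy-4-methoxybenzophenone); 2 ethyl (triphenylphosphoranylidene)acetate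
Product: 4 5-hydroxy-7-methoxy-4-phenylcoumarin, via aryl ester ylide 3 (not isolated)
Conditions: xylene, 140 °C
Reagents that add atoms: none
Why: One of the two equivalent phenols transesterifies the stabilised ylide to aryl ester ylide 3, whose intramolecular Wittig olefination of the diaryl ketone closes the pyranone with the alkene necessarily cis (Wittig olefination–lactonisation route to 4-arylcoumarins), and the mirror symmetry of cotoin leaves no regiochemical choice.

Step 2
Reactants: 4 5-hydroxy-7-methoxy-4-phenylcoumarin
Product: 6 (4R)-5-hydroxy-7-methoxy-4-phenylchroman-2-one, via bis-silyl ketene acetal 5 (not isolated)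
Conditions: Cu(OAc)2·H2O (cat.), (R)-DTBM-SEGPHOS (cat.), HSiMe(OEt)2 (excess), toluene, 0 °C to rt; then 1 M HCl, THF
Reagents that add atoms: none
Why: Ligated CuH (monovalent copper) formed from Cu(OAc)2·H2O and the silane should first silylate the phenol with loss of hydrogen and then deliver hydride to C4 (asymmetric conjugate reduction of a β,β-disubstituted unsaturated lactone), the bisphosphine selecting the enantiotopic face so that C4 becomes R, while trapping of the enolate as silyl ketene acetal 5 shields the carbonyl from 1,2-reduction until the acidic work-up.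

Step 3
Reactants: 6 (4R)-5-hydroxy-7-methoxy-4-phenylchroman-2-one
Product: 8 (4R)-6-formyl-5-hydroxy-7-methoxy-4-phenylchroman-2-one, via salicyl alcohol 7 (not isolated)
Conditions: MgCl2, Et3N, (CH2O)n, MeCN, reflux; 1 M HCl work-up
Reagents that add atoms: paraformaldehyde (as formaldehyde), C=O
Why: The ArOMgCl phenoxide binds formaldehyde and delivers it to the only free ortho carbon, C6, and salicyl alcohol 7 is oxidised in place by hydride transfer to a second formaldehyde (ortho-formylation of phenols of the Casnati–Skattebøl type), so C8, which is para to the phenol, should stay untouched.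

Step 4
Reactants: 9 methyl 4-(benzyloxy)benzoate; 10 trimethylsulfoxonium iodide
Product: 12 dimethylsulfoxonium 2-[4-(benzyloxy)phenyl]-2-oxoethylide, via dimethylsulfoxonium methylide 11 (not isolated)
Conditions: KOtBu, THF, reflux
Reagents that add atoms: none
Why: Methylide 11, formed from the salt with KOtBu, is acylated at carbon by the methyl ester, and the resulting β-keto sulfoxonium ion loses a proton to give the stabilised ylide (acylation of the Corey–Chaykovsky ylide).

Step 5
Reactants: 8 (4R)-6-formyl-5-hydroxy-7-methoxy-4-phenylchroman-2-one; 12 dimethylsulfoxonium 2-[4-(benzyloxy)phenyl]-2-oxoethylide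
Product: 14 (10R)-2-[4-(benzyloxy)phenyl]-5-methoxy-10-phenyl-9,10-dihydro-4H,8H-pyrano[2,3-f]chromene-4,8-dione (the lactone of the 4'-O-benzyl-5-O-methyl target), via beta-diketone 13 (not isolated)
Conditions: [Cp*RhCl2]2 (cat.), AgSbF6 (cat.), NaOAc, ClCH2CH2Cl, 80 °C
Reagents that add atoms: none
Why: The cationic Cp*Rh species (trivalent rhodium, chloride removed by AgSbF6) binds the phenoxide of 8 and, assisted by acetate, cleaves the formyl C–H bond to a five-membered acyl rhodacycle; ylide 12 then coordinates through carbon, loses dimethyl sulfoxide to a rhodium carbene, and migration of the acyl group onto the carbene carbon forms the C3–C4 bond, after which protonation releases beta-diketone 13 and returns the catalyst. The closest known reaction is the annulation of salicylaldehydes with aroyl sulfoxonium ylides to flavones through aldehyde C–H activation at trivalent rhodium, used here on a new substrate. Ring C then closes by 6-exo-trig addition of the phenol oxygen to the aroyl carbonyl (O1–C2 bond) and loss of water, driven by formation of the aromatic pyranone. No stereocentre is created, and the benzylic centre carries no hydrogen that is acidic or ionisable under these near-neutral conditions. The step needs regiocontrol of the ring closure and chemoselection for the aldehyde over the lactone: the first is secured because the hydroxyl between the formyl carbon and the carbon bearing the stereocentre is the only one free to direct rhodium and to cyclise, and the second because carboxylate-assisted C–H cleavage involves no nucleophile able to open the aryl ester.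

Step 6
Reactants: 14 the benzyl methyl ether lactone from step 5
Product: 15 (10R)-5-hydroxy-2-(4-hydroxyphenyl)-10-phenyl-9,10-dihydro-4H,8H-pyrano[2,3-f]chromene-4,8-dione
Conditions: BCl3, C6HMe5, CH2Cl2, −78 °C to rt; then H2O
Reagents that add atoms: none
Why: BCl3 chelated between the C4 carbonyl and the peri C5 oxygen should cleave that methyl ether and also ionise the benzyl ether, the benzyl cation being captured by pentamethylbenzene (Lewis-acid ether cleavage with a cation scavenger), while the lactone and the stereocentre are inert to a non-nucleophilic Lewis acid.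

Step 7
Reactants: 15 the dihydroxy flavone lactone from step 6
Product: 17 (3R)-3-[5,7-dihydroxy-2-(4-hydroxyphenyl)-4-oxo-4H-chromen-8-yl]-3-phenylpropanoic acid, via trilithium salt 16 (not isolated)
Conditions: LiOH, THF/H2O, 0 °C, argon; then 1 M HCl to pH 3, 0 °C
Reagents that add atoms: lithium hydroxide, [Li+].[OH-]; water, O
Why: Hydroxide should attack the activated aryl ester carbonyl (saponification of a phenolic lactone) far faster than it affects the flavone, and cold acidification of salt 16 to about pH 3 protonates carboxylate and phenoxides without giving the acid time to relactonise.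

**Compound list**

1 | cotoin (2,6-dihydroxy-4-methoxybenzophenone) | COc1cc(O)c(C(=O)c2ccccc2)c(O)c1 | starting material
2 | ethyl (triphenylphosphoranylidene)acetate | CCOC(=O)C=P(c1ccccc1)(c1ccccc1)c1ccccc1 | starting material
3 | 2-benzoyl-3-hydroxy-5-methoxyphenyl (triphenylphosphoranylidene)acetate | COc1cc(O)c(C(=O)c2ccccc2)c(OC(=O)C=P(c2ccccc2)(c2ccccc2)c2ccccc2)c1 | intermediate
4 | 5-hydroxy-7-methoxy-4-phenylcoumarin | COc1cc(O)c2c(-c3ccccc3)cc(=O)oc2c1 | intermediate
5 | (4R)-2,5-bis[diethoxy(methyl)silyloxy]-7-methoxy-4-phenyl-4H-chromene | COc1cc2OC(O[Si](C)(OCC)OCC)=C[C@H](c3ccccc3)c2c(O[Si](C)(OCC)OCC)c1 | intermediate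
6 | (4R)-5-hydroxy-7-methoxy-4-phenylchroman-2-one | COc1cc2OC(=O)C[C@H](c3ccccc3)c2c(O)c1 | intermediate
7 | (4R)-5-hydroxy-6-(hydroxymethyl)-7-methoxy-4-phenylchroman-2-one (magnesium salt in the flask) | OCc1c(OC)cc2OC(=O)C[C@H](c3ccccc3)c2c1O | intermediate
8 | (4R)-6-formyl-5-hydroxy-7-methoxy-4-phenylchroman-2-one | O=Cc1c(OC)cc2OC(=O)C[C@H](c3ccccc3)c2c1O | intermediate
9 | methyl 4-(benzyloxy)benzoate | COC(=O)c1ccc(OCc2ccccc2)cc1 | starting material
10 | trimethylsulfoxonium iodide | C[S+](C)(C)=O.[I-] | starting material
11 | dimethylsulfoxonium methylide | C=S(C)(C)=O | intermediate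
12 | dimethylsulfoxonium 2-[4-(benzyloxy)phenyl]-2-oxoethylide | CS(C)(=O)=CC(=O)c1ccc(OCc2ccccc2)cc1 | intermediate
13 | (4R)-6-{3-[4-(benzyloxy)phenyl]-3-oxopropanoyl}-5-hydroxy-7-methoxy-4-phenylchroman-2-one | O=C(CC(=O)c1ccc(OCc2ccccc2)cc1)c1c(OC)cc2OC(=O)C[C@H](c3ccccc3)c2c1O | intermediate
14 | (10R)-2-[4-(benzyloxy)phenyl]-5-methoxy-10-phenyl-9,10-dihydro-4H,8H-pyrano[2,3-f]chromene-4,8-dione | O=c1cc(-c2ccc(OCc3ccccc3)cc2)oc2c1c(OC)cc1OC(=O)C[C@H](c3ccccc3)c12 | intermediate
15 | (10R)-5-hydroxy-2-(4-hydroxyphenyl)-10-phenyl-9,10-dihydro-4H,8H-pyrano[2,3-f]chromene-4,8-dione | O=c1cc(-c2ccc(O)cc2)oc2c1c(O)cc1OC(=O)C[C@H](c3ccccc3)c12 | intermediate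
16 | trilithium salt of 17 (carboxylate, C7 phenoxide and C4' phenoxide; the chelated C5 hydroxyl drawn protonated) | [Li+].[Li+].[Li+].[O-]C(=O)C[C@H](c1ccccc1)c1c([O-])cc(O)c2c(=O)cc(-c3ccc([O-])cc3)oc12 | intermediate
17 | (3R)-3-[5,7-dihydroxy-2-(4-hydroxyphenyl)-4-oxo-4H-chromen-8-yl]-3-phenylpropanoic acid | O=C(O)C[C@H](c1ccccc1)c1c(O)cc(O)c2c(=O)cc(-c3ccc(O)cc3)oc12 | target

**Step count**

Total steps: 7. Longest linear sequence: 6 (steps 1, 2, 3, 5, 6, 7); step 4 is a one-step side branch.

**Steps most likely to fail**

Step 5. The directing phenoxide is crowded between the formyl group and the carbon carrying the phenyl-bearing stereocentre, so metalation of the formyl C–H bond may be slow. The reaction may also stall at beta-diketone 13, which can hold the catalyst as a chelate. A catalytic amount of TsOH·H2O added at the end should complete the dehydration if only the second problem arises. The fallback leaves C–H activation for a chalcone route and sets out from 6. C-acetylation ortho to the free hydroxyl (Ac2O, BF3·OEt2, 60 °C, then aqueous hydrolysis of the difluoroboron chelate) should give (4R)-6-acetyl-5-hydroxy-7-methoxy-4-phenylchroman-2-one F1. An acid-mediated Claisen–Schmidt condensation with 4-(benzyloxy)benzaldehyde (BF3·OEt2, dioxane, rt), chosen so that no base meets the lactone, should give (4R,E)-6-{3-[4-(benzyloxy)phenyl]acryloyl}-5-hydroxy-7-methoxy-4-phenylchroman-2-one F2. Oxidative cyclisation of this 2'-hydroxychalcone (I2 cat., DMSO, 120 °C) closes ring C and returns to the route at 14.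

Step 2. Hydride transfer to a β,β-diaryl carbon flanked by the peri oxygen may be sluggish or poorly face-selective, and the lactone may be reduced further to the lactol if the enolate is protonated before it is silylated. The fallback builds the stereocentre by aryl transfer instead of hydride transfer and sets out from 2. Heating 2 with 2,6-dihydroxy-4-methoxybenzaldehyde F3 (xylene, 140 °C) should give 5-hydroxy-7-methoxycoumarin F4 by the same olefination–lactonisation. Asymmetric 1,4-addition of phenylboronic acid (Rh(acac)(C2H4)2, (R)-SEGPHOS, dioxane/H2O, 60 °C; Hayashi–Miyaura reaction, ligand antipode chosen for the R product) then returns to the route at 6.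

Step 3. The methanol formed in the hydride-transfer stage may open the aryl lactone under the basic MgCl2/Et3N conditions, or oxidation may stop at salicyl alcohol 7. The fallback sets out from 6 and reaches 8 directly by Rieche formylation (Cl2CHOMe, TiCl4, CH2Cl2, 0 °C, then aqueous acid). This is an acidic, alcohol-free electrophilic formylation in which the titanium phenoxide steers the electrophile to the ortho carbon. It makes no new compound (F0).

Further compounds
F1 | step 5 | (4R)-6-acetyl-5-hydroxy-7-methoxy-4-phenylchroman-2-one | CC(=O)c1c(OC)cc2OC(=O)C[C@H](c3ccccc3)c2c1O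
F2 | step 5 | (4R,E)-6-{3-[4-(benzyloxy)phenyl]acryloyl}-5-hydroxy-7-methoxy-4-phenylchroman-2-one | O=C(/C=C/c1ccc(OCc2ccccc2)cc1)c1c(OC)cc2OC(=O)C[C@H](c3ccccc3)c2c1O
F3 | step 2 | 2,6-dihydroxy-4-methoxybenzaldehyde | COc1cc(O)c(C=O)c(O)c1
F4 | step 2 | 5-hydroxy-7-methoxycoumarin | COc1cc(O)c2ccc(=O)oc2c1
F0 | step 3 | none | none
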